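By 2.00 min at 100 °C the maple flask reads 18% of target, and at 25 min it reads 20%, so I look at a stall, not at a slow run.

| flask | starting material | second substrate | gas | free catalyst | temperature | remark | time |
|---|---|---|---|---|---|---|---|
| maple | 0.25 M | 0.25 M | 15 mM (held) | 0.25 mM | 100 °C | the very flask that is asked about, followed so far |  |
| alder | 0.25 M | 0.12 M | 15 mM (held) | 0.25 mM | 95 °C | run made earlier |  |
| flask | 0.25 M | 0.250 M | 15 mM (held) | 0.25 mM | 100 °C |  | 25 min |

maple run (percent of the starting material charged)

| time / min | target / % | starting material / % |
|---|---|---|
| 2.00 | 18 | 83 |
| 4.00 | 17 | 84 |
| 8.00 | 18 | 84 |
| 12.0 | 18 | 82 |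
| 25.0 | 20 | 82 |

alder run (percent of the starting material charged)

| time / s | target / % | starting material / % |
|---|---|---|
| 12.0 | 10 | 92 |
| 25.0 | 15 | 86 |
| 40.0 | 20 | 78 |
| 50.0 | 28 | 75 |
| 60.0 | 32 | 73 |

(readings scatter by 1.5 percentage points)

The five maple readings of target average 18.2%, but this is no ceiling of the chemistry, because the cooler alder run with less second substrate reaches 32%, more than the maple level, and is still climbing. Starting material still reads 82% in maple, so I suspect the catalyst.

I therefore count N = 182, the turnover number, target made per free catalyst charged, a reading that carries the scatter of the maple readings. By its last reading alder has made 320, more turns than maple, so N is no constant of the catalyst; but alder differs from maple in temperature as well as in second substrate, so these two runs do not separate the two settings, and as a working guess I let N vary inversely with second substrate, with temperature and the other settings held.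

* target, in percent of the starting material first charged, at 25 min
* the remedy with the largest gain of target, or "none" below 2 percentage points (alpha / gamma / epsilon / delta / none)
* target present, with what was taken out counted in, in percent of the starting material first charged, after epsilon
* target present, with what was taken out counted in, in percent of the starting material first charged, after delta

- alpha: at 25 min add free catalyst, 100% of the amount charged, then wait 8.0 min
- gamma: at 25 min take out 90% of the target then present, then wait 8.0 min
- epsilon: at 25 min raise the temperature by 15 K, then wait 8.0 min
- delta: change nothing and wait 8.0 min more

- target that was removed still counts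
- at the start none of the gas is in solution
- additions bring no volume worth counting

A fresh charge should then make N turns again, a gain of 18 percentage points, well above the margin, whereas removing target, heating or waiting acts on no working catalyst. I commit to 18.2% at 25 min, to alpha, and to the same 18.2% after epsilon and delta.

The forecast says 19%, alpha, 20% after epsilon and 19.4% after delta, on the ground that “the likeliest cause is that the catalyst has died”, and it expects 10 to 18 points from alpha.

The flask gives 18.0%, alpha with a gain of 19 points, 18.0% after epsilon and 18.0% after delta.

    starting material + reagent + free catalyst → free catalyst + target (k = 6400 M⁻² s⁻¹, Ea = 33.0 kJ mol⁻¹)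
    second substrate + reagent + free catalyst → free catalyst + second product (k = 1300 M⁻² s⁻¹, Ea = 43.0 kJ mol⁻¹)
    gas ⇌ reagent, rate k3*(csat - [reagent]) (kL = 0.240 s⁻¹)
    second substrate + free catalyst → spent catalyst (k = 0.250 M⁻¹ s⁻¹, Ea = 61.0 kJ mol⁻¹)
    (constants at 100 °C)

At 25.0 min the flask holds free catalyst at 0% and spent catalyst at 100%, and the second charge of alpha gains 19 points against my 18 points. The neighbour flask is this one charged with 0.42 M of second substrate, so my working guess scales N to 108 turns, which is 10.8% of target, in percent of the starting material charged. At 25.0 min that neighbour flask holds 9.87% of target, with spent catalyst at 100% and starting material at 90%.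

The readings stem from a simulated flask from invented constants; noise was put on by code.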